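**Retrosynthetic overview**
- Feature: in the phenol ring the two oxygens sit on adjacent carbons (C1–OH, C2–O–aryl) of a 1,3-dibromobenzene core, with Br at C3 and C5 both meta to C1–OH, which bromination of a phenol cannot give. C2–O is flanked by C3–Br and C1–O by C6–H.
- Last disconnections: the O–Si bond, then the diaryl ether bond at C2–O, formed without a metal from a C1–O-silylated 3,5-dibromocatechol and a symmetric bis(5-bromo-2-methoxyphenyl)iodonium salt.
- The monosilyl catechol comes from a cis-dihydrodiol by silylation of the less hindered C1–OH, oxidation of the C2 carbinol and tautomerisation.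
- Key disconnection: both ring C–O bonds come from dioxygenase cis-dihydroxylation of the C4–C5 bond of 1,3-dibromobenzene.
- Ring order: no ring is built; both benzene rings are purchased, and the phenol ring is dearomatised in step 1 and rearomatised in step 3.

Key step: step 1

Remark: the target has no stereocentre, so no enantiocontrol is needed; the two stereocentres of the dihydrodiol are transient and are erased in step 3.

Step 1
Reactants: 1 1,3-dibromobenzene
Product: 2 (1S,2S)-3,5-dibromocyclohexa-3,5-diene-1,2-diol (cis)
Conditions: E. coli JM109(pDTG601) whole cells (toluene dioxygenase, IPTG-induced), glucose feed, air, pH 7 mineral medium, 35 °C; EtOAc extraction from base-washed glassware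
Reagents that add atoms: dioxygen, O=O
Why: The Rieske non-heme iron dioxygenase binds the arene beside its mononuclear iron, and the iron-bound activated dioxygen delivers both oxygen atoms to one face of a single ring C=C, so the two C–O bonds form suprafacially with loss of aromaticity and no ring is closed. The closest known reaction type is the whole-cell toluene dioxygenase cis-dihydroxylation of bromobenzene and of dihalobenzenes. The enzyme does not oxidise a halogen-bearing carbon, so only the C4–C5 bond and its mirror image C5–C6 can react, and both give the same constitution, with one oxygen next to C–Br (future C2) and one next to C–H (future C1). The two new stereocentres (1S,2S, cis) are set by the active site, which places the bromine-bearing edge as it does for bromobenzene; they are not needed later. The step needs only regioselectivity, and this is secured by the mirror symmetry of the substrate together with the enzyme's avoidance of ipso carbons.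

Step 2
Reactants: 2 (1S,2S)-3,5-dibromocyclohexa-3,5-diene-1,2-diol
Product: 3 (1S,6S)-2,4-dibromo-6-[(tert-butyldiphenylsilyl)oxy]cyclohexa-2,4-dien-1-ol
Conditions: TBDPSCl (1.05 equiv), imidazole, DMF, 0 °C → rt
Reagents that add atoms: tert-butyldiphenylsilyl chloride, CC(C)(C)[Si](Cl)(c1ccccc1)c1ccccc1
Why: Imidazole-promoted silyl ether formation with a bulky chlorosilane should go to the C1 hydroxyl, flanked by the vinylic C6–H, in preference to the C2 hydroxyl, which is crowded and inductively deactivated by the adjacent C3–Br; no stereocentre is formed or touched.

Step 3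
Reactants: 3 (1S,6S)-2,4-dibromo-6-[(tert-butyldiphenylsilyl)oxy]cyclohexa-2,4-dien-1-ol
Product: 5 2,4-dibromo-6-[(tert-butyldiphenylsilyl)oxy]phenol, via silyloxy dienone 4 (not isolated)
Conditions: Dess–Martin periodinane (1.1 equiv), NaHCO3, CH2Cl2, 0 °C; aq. Na2S2O3/NaHCO3
Reagents that add atoms: none
Why: Dess–Martin oxidation of the remaining secondary allylic alcohol under bicarbonate buffer gives the 6-silyloxycyclohexa-2,4-dienone 4, whose C6–H enolises at once (keto–phenol tautomerisation) to regain aromaticity, so both stereocentres vanish and the free phenol appears only on the bromine-flanked oxygen.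

Step 4
Reactants: 6 4-bromo-2-iodoanisole; 7 4-bromoanisole
Product: 9 bis(5-bromo-2-methoxyphenyl)iodonium 4-methylbenzenesulfonate, via hydroxy(tosyloxy)iodoarene 8 (not isolated)
Conditions: mCPBA (1.1 equiv), TsOH·H2O (1.1 equiv), CH2Cl2/CF3CH2OH, rt → 40 °C; Et2O trituration
Reagents that add atoms: p-toluenesulfonic acid, Cc1ccc(cc1)S(=O)(=O)O
Why: In this one-pot diaryliodonium tosylate synthesis, mCPBA and TsOH oxidise the aryl iodide to the iodine(III) species 8, which undergoes electrophilic aromatic substitution with 4-bromoanisole at the only activated open position, ortho to OMe (para is blocked by Br), and the symmetric salt removes any question of which aryl group is transferred later.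

Step 5
Reactants: 5 2,4-dibromo-6-[(tert-butyldiphenylsilyl)oxy]phenol; 9 bis(5-bromo-2-methoxyphenyl)iodonium 4-methylbenzenesulfonate
Product: 10 tert-butyl[3,5-dibromo-2-(5-bromo-2-methoxyphenoxy)phenoxy]diphenylsilane
Conditions: t-BuOK (1.0 equiv), THF, 0 °C; then 9 (1.2 equiv), 0 → 40 °C
Reagents that add atoms: none
Why: Metal-free O-arylation of a phenoxide with a diaryliodonium salt (ligand exchange at iodine(III), then ligand coupling at the ipso carbon) tolerates ortho substituents on both partners and leaves the three C–Br bonds untouched, and the bulky silyl group should stay on the less hindered C1 oxygen so that only the C2 phenoxide is arylated.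

Step 6
Reactants: 10 tert-butyl[3,5-dibromo-2-(5-bromo-2-methoxyphenoxy)phenoxy]diphenylsilane
Product: 11 3,5-dibromo-2-(5-bromo-2-methoxyphenoxy)phenol
Conditions: TBAF (1.1 equiv), AcOH (1.2 equiv), THF, 0 °C
Reagents that add atoms: none
Why: Fluoride cleaves the aryl silyl ether (driven by the strong Si–F bond) under acetic acid buffering, which keeps the liberated bromophenol protonated and leaves the diaryl ether, the methyl ether and the C–Br bonds untouched.

**Compound list**
1 | 1,3-dibromobenzene | Brc1cccc(Br)c1 | starting material
2 | (1S,2S)-3,5-dibromocyclohexa-3,5-diene-1,2-diol (cis) | O[C@H]1C=C(Br)C=C(Br)[C@H]1O | intermediate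
3 | (1S,6S)-2,4-dibromo-6-[(tert-butyldiphenylsilyl)oxy]cyclohexa-2,4-dien-1-ol | CC(C)(C)[Si](c1ccccc1)(c1ccccc1)O[C@H]1C=C(Br)C=C(Br)[C@H]1O | intermediate
4 | (6S)-2,4-dibromo-6-[(tert-butyldiphenylsilyl)oxy]cyclohexa-2,4-dien-1-one | CC(C)(C)[Si](c1ccccc1)(c1ccccc1)O[C@H]1C=C(Br)C=C(Br)C1=O | intermediate
5 | 2,4-dibromo-6-[(tert-butyldiphenylsilyl)oxy]phenol | CC(C)(C)[Si](c1ccccc1)(c1ccccc1)Oc1cc(Br)cc(Br)c1O | intermediate
6 | 4-bromo-2-iodoanisole | COc1ccc(Br)cc1I | starting material
7 | 4-bromoanisole | COc1ccc(Br)cc1 | starting material
8 | [(5-bromo-2-methoxyphenyl)(hydroxy)-λ3-iodanyl] 4-methylbenzenesulfonate | COc1ccc(Br)cc1I(O)OS(=O)(=O)c1ccc(C)cc1 | intermediate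
9 | bis(5-bromo-2-methoxyphenyl)iodonium 4-methylbenzenesulfonate | COc1ccc(Br)cc1[I+]c1cc(Br)ccc1OC.Cc1ccc(cc1)S(=O)(=O)[O-] | intermediate
10 | tert-butyl[3,5-dibromo-2-(5-bromo-2-methoxyphenoxy)phenoxy]diphenylsilane | COc1ccc(Br)cc1Oc1c(O[Si](c2ccccc2)(c2ccccc2)C(C)(C)C)cc(Br)cc1Br | intermediate
11 | 3,5-dibromo-2-(5-bromo-2-methoxyphenoxy)phenol | COc1ccc(Br)cc1Oc1c(O)cc(Br)cc1Br | target

Total step count: 6. Longest linear sequence: 5 steps (steps 1, 2, 3, 5, 6); step 4 is a one-step side branch.

**Steps most likely to fail**

Step 3 (oxidation and rearomatisation). Once the C2 oxygen is bound to iodine(V), elimination across C1–C2 can compete and expel that oxygen, the acetic acid released can dehydrate the dienol, and the newly formed phenol can be oxidised further. The fallback sets out from diol 2 and also bypasses step 2. Dehydrogenation with whole cells that express the NAD+-dependent cis-dihydrodiol dehydrogenase next to the dioxygenase should give 3,5-dibromocatechol F1 without any activation of oxygen as a leaving group. Monosilylation of this catechol with TBDPSCl and imidazole in DMF, where the bulky silyl group should settle on the oxygen flanked by C–H, comes back to the route at phenol 5.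

Step 5 (O-arylation). A 1,4-shift of the silyl group from one catechol oxygen to the other in the potassium phenoxide would lead to arylation of the wrong oxygen. The base can also trigger aryne formation from the iodonium salt by deprotonation between iodine and bromine, and ligand coupling of the electron-rich, ortho-substituted aryl group may be slow. The fallback sets out from phenol 5: Chan–Lam coupling with purchased (5-bromo-2-methoxyphenyl)boronic acid (Cu(OAc)2, pyridine, 4 Å molecular sieves, CH2Cl2, air, rt). This copper(II)-mediated oxidative C–O coupling runs under an amine base without a free alkali phenoxide and at a temperature where C–Br bonds do not react. It comes back to the route at silyl ether 10 and makes no new compound (F0).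

Step 1 (dioxygenation). Toxicity and poor uptake of the dihalobenzene can limit conversion, turnover of this doubly deactivated arene can be slow, and the diol can dehydrate to bromophenols during extraction and concentration. The fallback replaces the enzymatic oxygenation by a chemical one and sets out from iodonium salt 9. O-Arylation of purchased 3,5-dibromo-2-hydroxybenzaldehyde with 9 (t-BuOK, THF) should give 3,5-dibromo-2-(5-bromo-2-methoxyphenoxy)benzaldehyde F2. Baeyer–Villiger oxidation (mCPBA, CH2Cl2) should convert the formyl group into the ester 3,5-dibromo-2-(5-bromo-2-methoxyphenoxy)phenyl formate F3. Saponification (aq. NaOH, MeOH, then acid) comes back to the route at target 11.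

**Further compounds**
F1 | step 3 | 3,5-dibromobenzene-1,2-diol (3,5-dibromocatechol) | Oc1cc(Br)cc(Br)c1O
F0 | step 5 | none | none
F2 | step 1 | 3,5-dibromo-2-(5-bromo-2-methoxyphenoxy)benzaldehyde | COc1ccc(Br)cc1Oc1c(C=O)cc(Br)cc1Br
F3 | step 1 | 3,5-dibromo-2-(5-bromo-2-methoxyphenoxy)phenyl formate | COc1ccc(Br)cc1Oc1c(OC=O)cc(Br)cc1Br
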